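**Retrosynthetic overview** (labdane numbering: ring A = C1–C5 and C10, ring B = C5–C10; C4 carries methyl C18 (α) and ester carbon C19 (β), C10 methyl C20, C8 methyl C17, C9 the chain C11–C16)
- Side chain last: the C15 acetate comes from a C13 methyl ketone, kept as a dioxolane until the end, by Horner–Wadsworth–Emmons olefination, ester reduction and acetylation.
- Ring A second: the C4 quaternary centre and the C5 hydrogen are set together by Li/NH3 reductive methylation of a C4=C5 enoate. That enoate is annulated onto a C1 aldehyde/C5 ketone by Wittig (C1=C2) and intramolecular Horner–Wadsworth–Emmons (C4=C5) olefination with one C2–C3–C4(C19) reagent.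
- Ring B first, by ring expansion: C10, with C20 and an ester that becomes C1, is inserted between C5 and C9 of a cyclopentenone with ethyl 2-diazopropanoate under a chiral Sc(OTf)3 catalyst. This sets C10, from which C5 and C4 are relayed.
- Feature used: ring B without C10 is a 3-methyl-2-alkylcyclopent-2-enone (C5 carbonyl, tetrasubstituted C8=C9 carrying C17 and the side chain), made from a 2,5-diketone by Stetter reaction and aldol condensation.

Key step: step 5

Remark: the sense of induction of the scandium catalyst in step 5 cannot be predicted with certainty; it is assumed that a trial run identifies the ligand antipode that gives (1R)-11, both antipodes being accessible from the two pipecolic acids.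

Step 1
Reactants: 1 2-(3-chloropropyl)-2-methyl-1,3-dioxolane
Product: 3 4-(2-methyl-1,3-dioxolan-2-yl)butanal, via Grignard reagent 2 (not isolated)
Conditions: Mg, THF, reflux (BrCH2CH2Br initiation); then DMF, 0 °C → rt; aq NH4Cl
Reagents that add atoms: N,N-dimethylformamide, CN(C)C=O
Why: Grignard formation from the primary chloride and Bouveault formylation with DMF should give the aldehyde after mild NH4Cl hydrolysis of the hemiaminal salt, which leaves the dioxolane intact.

Step 2
Reactants: 3 4-(2-methyl-1,3-dioxolan-2-yl)butanal; 4 methyl vinyl ketone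
Product: 5 8-(2-methyl-1,3-dioxolan-2-yl)octane-2,5-dione
Conditions: 3-benzyl-5-(2-hydroxyethyl)-4-methylthiazolium chloride (10 mol %), Et3N, EtOH, 80 °C
Reagents that add atoms: none
Why: Stetter reaction, in which the thiazolium-derived carbene turns the aliphatic aldehyde into an acyl anion equivalent that adds 1,4 to the enone, the standard entry to 2,5-diketones, and the base-stable ketal is not affected.

Step 3
Reactants: 5 8-(2-methyl-1,3-dioxolan-2-yl)octane-2,5-dione
Product: 7 3-methyl-2-[2-(2-methyl-1,3-dioxolan-2-yl)ethyl]cyclopent-2-en-1-one, via aldol ketol 6 (not isolated)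
Conditions: 2% aq NaOH, EtOH, reflux
Reagents that add atoms: none
Why: Intramolecular aldol condensation of a 2,5-diketone, in which the internal CH2 enolate (future C9) closes on the methyl ketone (future C8) and the ketol dehydrates to the more substituted enone, the thermodynamic product under hydroxide; the ketal keeps the third carbonyl out of the condensation.

Step 4
Reactants: 8 ethyl 2-methyl-3-oxobutanoate (ethyl 2-methylacetoacetate)
Product: 9 ethyl 2-diazopropanoate
Conditions: 4-acetamidobenzenesulfonyl azide, DBU, MeCN, 0 °C → rt; used as a solution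
Reagents that add atoms: 4-acetamidobenzenesulfonyl azide, CC(=O)Nc1ccc(cc1)S(=O)(=O)N=[N+]=[N-]
Why: Regitz diazo transfer with deacylation, in which the azide reacts at the enolate carbon and the adduct passes its acetyl group to the sulfonamide nitrogen, leaving the α-diazo ester.

Step 5
Reactants: 7 3-methyl-2-[2-(2-methyl-1,3-dioxolan-2-yl)ethyl]cyclopent-2-en-1-one; 9 ethyl 2-diazopropanoate
Product: 11 ethyl (1R)-1,3-dimethyl-6-oxo-2-[2-(2-methyl-1,3-dioxolan-2-yl)ethyl]cyclohex-2-ene-1-carboxylate, via diazonium alkoxide 10 (not isolated)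
Conditions: Sc(OTf)3 (10 mol %), C2-symmetric 1,1'-(propane-1,3-diyl)bis{2-[(2,6-diisopropylphenyl)carbamoyl]piperidine 1-oxide} (11 mol %, antipode chosen to give (1R)-11), 4 Å molecular sieves, CH2Cl2, −20 °C, slow addition of 9
Reagents that add atoms: none
Why: Proposed new method: the ligated trivalent scandium centre binds the enone oxygen of 7, the nucleophilic diazo carbon of 9 adds 1,2 to the carbonyl carbon C5 to give the diazonium alkoxide 10, and the alkenyl carbon C9, held anti to the departing N2, shifts from C5 to the diazo carbon in a Tiffeneau–Demjanov-type 1,2-shift while the C5 carbonyl is re-formed. The closest known reaction types are chiral-Lewis-acid-catalysed (Sc(OTf)3–N,N'-dioxide, aluminium–BINOL) homologations of cyclic ketones with α-alkyl α-diazo esters that create α-quaternary β-keto esters, and alkenyl migration in Lewis-acid-promoted diazoacetate homologation of enones. Ring B is closed by one-carbon ring expansion of the five-membered ring, both new bonds (C5–C10 and C9–C10) ending at the inserted carbon, so no cyclisation is involved. The C10 centre is controlled by the chiral ligand on scandium, which selects the enantioface of the diazo carbon that bonds to C5; the shift is stereospecific with inversion at that carbon and the quaternary product cannot racemise. The step needs alkenyl-over-CH2 migration and 1,2-addition in preference to cycloaddition or conjugate addition: the first rests on the higher migratory aptitude of the π-donating alkenyl carbon, the second on the fully substituted C8=C9 bond, which blocks pyrazoline formation and attack at C8, and the more hindered product ketone should not be homologated again.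

Step 6
Reactants: 11 ethyl (1R)-1,3-dimethyl-6-oxo-2-[2-(2-methyl-1,3-dioxolan-2-yl)ethyl]cyclohex-2-ene-1-carboxylate
Product: 12 (2S)-2-(hydroxymethyl)-2,4-dimethyl-3-[2-(2-methyl-1,3-dioxolan-2-yl)ethyl]cyclohex-3-en-1-ol (both C1 epimers)
Conditions: LiAlH4, THF, 0 °C → rt; aq potassium sodium tartrate
Reagents that add atoms: none
Why: LiAlH4 reduction of ketone and hindered ester to the 1,3-diol (the carbinol configuration is irrelevant because it is reoxidised) leaves the tetrasubstituted alkene, the dioxolane and the quaternary centre untouched.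

Step 7
Reactants: 12 (2S)-2-(hydroxymethyl)-2,4-dimethyl-3-[2-(2-methyl-1,3-dioxolan-2-yl)ethyl]cyclohex-3-en-1-ol
Product: 13 (1S)-1,3-dimethyl-6-oxo-2-[2-(2-methyl-1,3-dioxolan-2-yl)ethyl]cyclohex-2-ene-1-carbaldehyde
Conditions: Dess–Martin periodinane, pyridine, CH2Cl2, 0 °C → rt; used at once
Reagents that add atoms: none
Why: Buffered Dess–Martin oxidation converts both alcohols under near-neutral conditions that keep the ketal, and the keto aldehyde has no α-hydrogen at C10 and so cannot epimerise.

Step 8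
Reactants: 14 methyl 2-(diethoxyphosphoryl)acetate (1.5 equiv); 15 ethenyl(triphenyl)phosphonium bromide
Product: 16 [3-(diethoxyphosphoryl)-4-methoxy-4-oxobutyl]triphenylphosphonium bromide (racemic)
Conditions: NaH (10 mol %), THF–DMF, 0 °C → rt; precipitation with Et2O
Reagents that add atoms: none
Why: Michael addition of the phosphonoacetate carbanion to the vinylphosphonium salt gives an ylide that is protonated by further phosphonoacetate, so catalytic base suffices, and the excess of 14 limits double addition.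

Step 9
Reactants: 13 (1S)-1,3-dimethyl-6-oxo-2-[2-(2-methyl-1,3-dioxolan-2-yl)ethyl]cyclohex-2-ene-1-carbaldehyde; 16 [3-(diethoxyphosphoryl)-4-methoxy-4-oxobutyl]triphenylphosphonium bromide
Product: 19 methyl (4aR)-4a,6-dimethyl-5-[2-(2-methyl-1,3-dioxolan-2-yl)ethyl]-2,4a,7,8-tetrahydronaphthalene-1-carboxylate, via phosphonium ylide carbanion 17 (not isolated), via Z keto phosphonate 18 (not isolated)
Conditions: 16 (1.0 equiv), KN(SiMe3)2 (2.0 equiv), THF, −78 → −40 °C; then 13, −78 °C → rt; then 50 °C
Reagents that add atoms: none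
Why: Double deprotonation gives a non-stabilised, salt-free ylide that also carries the less reactive phosphonoacetate carbanion; the ylide should undergo Z-selective Wittig olefination at the aldehyde (C1=C2) in preference to the hindered C5 ketone, and on warming the phosphonate carbanion, held close by the cis alkene, should close ring A by intramolecular Horner–Wadsworth–Emmons olefination of the ketone (C4=C5), both equivalents of base being consumed so that the skipped diene is not isomerised.

Step 10
Reactants: 19 methyl (4aR)-4a,6-dimethyl-5-[2-(2-methyl-1,3-dioxolan-2-yl)ethyl]-2,4a,7,8-tetrahydronaphthalene-1-carboxylate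
Product: 20 methyl (4aR)-4a,6-dimethyl-5-[2-(2-methyl-1,3-dioxolan-2-yl)ethyl]-2,3,4,4a,7,8-hexahydronaphthalene-1-carboxylate
Conditions: H2 (1 atm), RhCl(PPh3)3 (5 mol %), toluene–EtOH, rt
Reagents that add atoms: none
Why: Homogeneous hydrogenation with RhCl(PPh3)3 reduces the cis-disubstituted C1=C2 alkene, as it does for ring alkenes next to a quaternary carbon in steroidal dienones, while the two tetrasubstituted alkenes (C4=C5 enoate and C8=C9) are too hindered to coordinate.

Step 11
Reactants: 20 methyl (4aR)-4a,6-dimethyl-5-[2-(2-methyl-1,3-dioxolan-2-yl)ethyl]-2,3,4,4a,7,8-hexahydronaphthalene-1-carboxylate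
Product: 22 methyl (1S,4aS,8aR)-1,4a,6-trimethyl-5-[2-(2-methyl-1,3-dioxolan-2-yl)ethyl]-1,2,3,4,4a,7,8,8a-octahydronaphthalene-1-carboxylate, via lithium ester enolate 21 (not isolated)
Conditions: Li, NH3(l)–THF, t-BuOH (1 equiv), −78 °C; isoprene; then MeI, −78 → −33 °C
Reagents that add atoms: methyl iodide, CI
Why: Dissolving-metal (Birch-type) reductive alkylation of an α,β-unsaturated ester: reduction and protonation at C5 from the α face, anti to the axial C10 methyl, should give the trans ring fusion and the exocyclic ester enolate, which methyl iodide attacks from the equatorial α face away from the 1,3-diaxial C10 methyl, so that C18 is α and the ester C19 axial β, both new centres being relayed from C10.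

Step 12
Reactants: 22 methyl (1S,4aS,8aR)-1,4a,6-trimethyl-5-[2-(2-methyl-1,3-dioxolan-2-yl)ethyl]-1,2,3,4,4a,7,8,8a-octahydronaphthalene-1-carboxylate
Product: 23 methyl (1S,4aS,8aR)-1,4a,6-trimethyl-5-(3-oxobutyl)-1,2,3,4,4a,7,8,8a-octahydronaphthalene-1-carboxylate
Conditions: 1 M aq HCl, THF, rt
Reagents that add atoms: water, O
Why: Acid-catalysed ketal hydrolysis frees the methyl ketone; dilute acid does not touch the hindered ester, and the C8=C9 alkene already sits in its most stable position.

Step 13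
Reactants: 23 methyl (1S,4aS,8aR)-1,4a,6-trimethyl-5-(3-oxobutyl)-1,2,3,4,4a,7,8,8a-octahydronaphthalene-1-carboxylate; 24 triethyl phosphonoacetate
Product: 25 methyl (1S,4aS,8aR)-5-[(3E)-5-ethoxy-3-methyl-5-oxopent-3-en-1-yl]-1,4a,6-trimethyl-1,2,3,4,4a,7,8,8a-octahydronaphthalene-1-carboxylate
Conditions: NaH, THF, 0 °C → 50 °C; chromatographic removal of the Z isomer
Reagents that add atoms: none
Why: Horner–Wadsworth–Emmons olefination of the methyl ketone should favour the E enoate (ester trans to the larger CH2 chain), and the neopentyl axial C19 ester does not react.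

Step 14
Reactants: 25 methyl (1S,4aS,8aR)-5-[(3E)-5-ethoxy-3-methyl-5-oxopent-3-en-1-yl]-1,4a,6-trimethyl-1,2,3,4,4a,7,8,8a-octahydronaphthalene-1-carboxylate
Product: 26 methyl (1S,4aS,8aR)-5-[(3E)-5-hydroxy-3-methylpent-3-en-1-yl]-1,4a,6-trimethyl-1,2,3,4,4a,7,8,8a-octahydronaphthalene-1-carboxylate
Conditions: i-Bu2AlH (2.2 equiv), CH2Cl2, −78 °C; aq potassium sodium tartrate
Reagents that add atoms: none
Why: i-Bu2AlH reduction of the unhindered conjugated ethyl ester to the allylic alcohol at low temperature should spare the axial methyl ester on quaternary C4, which is shielded by the C10 methyl and the C6 methylene.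

Step 15
Reactants: 26 methyl (1S,4aS,8aR)-5-[(3E)-5-hydroxy-3-methylpent-3-en-1-yl]-1,4a,6-trimethyl-1,2,3,4,4a,7,8,8a-octahydronaphthalene-1-carboxylate
Product: 27 methyl (1S,4aS,8aR)-5-[(3E)-5-acetoxy-3-methylpent-3-en-1-yl]-1,4a,6-trimethyl-1,2,3,4,4a,7,8,8a-octahydronaphthalene-1-carboxylate (CNP0206695.1)
Conditions: Ac2O, pyridine, DMAP (cat.), CH2Cl2, rt
Reagents that add atoms: acetic anhydride, CC(=O)OC(C)=O
Why: DMAP-catalysed acetylation of the primary allylic alcohol changes no stereocentre and no alkene.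

**Compound list**
1 | 2-(3-chloropropyl)-2-methyl-1,3-dioxolane | CC1(CCCCl)OCCO1 | starting material
2 | [3-(2-methyl-1,3-dioxolan-2-yl)propyl]magnesium chloride | CC1(CCC[Mg]Cl)OCCO1 | intermediate
3 | 4-(2-methyl-1,3-dioxolan-2-yl)butanal | CC1(CCCC=O)OCCO1 | intermediate
4 | methyl vinyl ketone (but-3-en-2-one) | CC(=O)C=C | starting material
5 | 8-(2-methyl-1,3-dioxolan-2-yl)octane-2,5-dione | CC(=O)CCC(=O)CCCC1(C)OCCO1 | intermediate
6 | 3-hydroxy-3-methyl-2-[2-(2-methyl-1,3-dioxolan-2-yl)ethyl]cyclopentan-1-one (diastereomer mixture) | CC1(O)CCC(=O)C1CCC2(C)OCCO2 | intermediate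
7 | 3-methyl-2-[2-(2-methyl-1,3-dioxolan-2-yl)ethyl]cyclopent-2-en-1-one | CC1=C(CCC2(C)OCCO2)C(=O)CC1 | intermediate
8 | ethyl 2-methyl-3-oxobutanoate | CCOC(=O)C(C)C(C)=O | starting material
9 | ethyl 2-diazopropanoate | CCOC(=O)C(C)=[N+]=[N-] | intermediate
10 | scandium-bound zwitterion ethyl 2-diazonio-2-{3-methyl-2-[2-(2-methyl-1,3-dioxolan-2-yl)ethyl]-1-oxidocyclopent-2-en-1-yl}propanoate (carbinol configuration not assigned) | CCOC(=O)[C@@](C)([N+]#N)C1([O-])CCC(C)=C1CCC2(C)OCCO2 | intermediate
11 | ethyl (1R)-1,3-dimethyl-6-oxo-2-[2-(2-methyl-1,3-dioxolan-2-yl)ethyl]cyclohex-2-ene-1-carboxylate | CCOC(=O)[C@@]1(C)C(=O)CCC(C)=C1CCC2(C)OCCO2 | intermediate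
12 | (2S)-2-(hydroxymethyl)-2,4-dimethyl-3-[2-(2-methyl-1,3-dioxolan-2-yl)ethyl]cyclohex-3-en-1-ol (both C1 epimers) | OC[C@@]1(C)C(O)CCC(C)=C1CCC2(C)OCCO2 | intermediate
13 | (1S)-1,3-dimethyl-6-oxo-2-[2-(2-methyl-1,3-dioxolan-2-yl)ethyl]cyclohex-2-ene-1-carbaldehyde | O=C[C@@]1(C)C(=O)CCC(C)=C1CCC2(C)OCCO2 | intermediate
14 | methyl 2-(diethoxyphosphoryl)acetate | COC(=O)CP(=O)(OCC)OCC | starting material
15 | ethenyl(triphenyl)phosphonium bromide | C=C[P+](c1ccccc1)(c1ccccc1)c1ccccc1.[Br-] | starting material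
16 | [3-(diethoxyphosphoryl)-4-methoxy-4-oxobutyl]triphenylphosphonium bromide (racemic) | COC(=O)C(CC[P+](c1ccccc1)(c1ccccc1)c1ccccc1)P(=O)(OCC)OCC.[Br-] | intermediate
17 | potassium 1-(diethoxyphosphoryl)-1-(methoxycarbonyl)-3-(triphenylphosphoranylidene)propan-1-ide | COC(=O)[C-](CC=P(c1ccccc1)(c1ccccc1)c1ccccc1)P(=O)(OCC)OCC.[K+] | intermediate
18 | methyl (4Z)-2-(diethoxyphosphoryl)-5-{(1R)-1,3-dimethyl-6-oxo-2-[2-(2-methyl-1,3-dioxolan-2-yl)ethyl]cyclohex-2-en-1-yl}pent-4-enoate (both C2 epimers; present as its potassium carbanion) | COC(=O)C(C/C=C\[C@@]1(C)C(=O)CCC(C)=C1CCC2(C)OCCO2)P(=O)(OCC)OCC | intermediate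
19 | methyl (4aR)-4a,6-dimethyl-5-[2-(2-methyl-1,3-dioxolan-2-yl)ethyl]-2,4a,7,8-tetrahydronaphthalene-1-carboxylate | COC(=O)C1=C2CCC(C)=C(CCC3(C)OCCO3)[C@@]2(C)C=CC1 | intermediate
20 | methyl (4aR)-4a,6-dimethyl-5-[2-(2-methyl-1,3-dioxolan-2-yl)ethyl]-2,3,4,4a,7,8-hexahydronaphthalene-1-carboxylate | COC(=O)C1=C2CCC(C)=C(CCC3(C)OCCO3)[C@@]2(C)CCC1 | intermediate
21 | lithium enolate of the C19 methyl ester (C4=C19 enolate, 5α-H, 10β-methyl, trans-fused) | COC(O[Li])=C1CCC[C@]2(C)C(CCC3(C)OCCO3)=C(C)CC[C@@H]12 | intermediate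
22 | methyl (1S,4aS,8aR)-1,4a,6-trimethyl-5-[2-(2-methyl-1,3-dioxolan-2-yl)ethyl]-1,2,3,4,4a,7,8,8a-octahydronaphthalene-1-carboxylate | COC(=O)[C@@]1(C)CCC[C@]2(C)C(CCC3(C)OCCO3)=C(C)CC[C@@H]12 | intermediate
23 | methyl (1S,4aS,8aR)-1,4a,6-trimethyl-5-(3-oxobutyl)-1,2,3,4,4a,7,8,8a-octahydronaphthalene-1-carboxylate | COC(=O)[C@@]1(C)CCC[C@]2(C)C(CCC(C)=O)=C(C)CC[C@@H]12 | intermediate
24 | triethyl phosphonoacetate | CCOC(=O)CP(=O)(OCC)OCC | starting material
25 | methyl (1S,4aS,8aR)-5-[(3E)-5-ethoxy-3-methyl-5-oxopent-3-en-1-yl]-1,4a,6-trimethyl-1,2,3,4,4a,7,8,8a-octahydronaphthalene-1-carboxylate | COC(=O)[C@@]1(C)CCC[C@]2(C)C(CC/C(C)=C/C(=O)OCC)=C(C)CC[C@@H]12 | intermediate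
26 | methyl (1S,4aS,8aR)-5-[(3E)-5-hydroxy-3-methylpent-3-en-1-yl]-1,4a,6-trimethyl-1,2,3,4,4a,7,8,8a-octahydronaphthalene-1-carboxylate | COC(=O)[C@@]1(C)CCC[C@]2(C)C(CC/C(C)=C/CO)=C(C)CC[C@@H]12 | intermediate
27 | methyl (1S,4aS,8aR)-5-[(3E)-5-acetoxy-3-methylpent-3-en-1-yl]-1,4a,6-trimethyl-1,2,3,4,4a,7,8,8a-octahydronaphthalene-1-carboxylate | COC(=O)[C@@]1(C)CCC[C@]2(C)C(CC/C(C)=C/COC(C)=O)=C(C)CC[C@@H]12 | target

**Step count**
Total: 15 steps. Longest linear sequence: 13 steps (steps 1, 2, 3, 5, 6, 7, 9, 10, 11, 12, 13, 14, 15); steps 4 and 8 are side branches.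

**Steps most likely to fail**

Step 5 (proposed new method). The process at risk is migration of the ring CH2 (C6) in place of the fully substituted alkenyl carbon C9, poor enantioface discrimination at the diazo carbon, or ionisation of the dioxolane on scandium. The fallback uses known chemistry and separates carbon insertion from creation of the stereocentre; it sets out from 7 and comes back at 11. Enone 7 is homologated with ethyl diazoacetate and BF3·OEt2 (CH2Cl2, −78 → 0 °C), the Lewis-acid-promoted diazoacetate ring expansion in which the alkenyl carbon of an enone migrates to a secondary carbon, to give the racemic, enolisable β-keto ester ethyl 3-methyl-6-oxo-2-[2-(2-methyl-1,3-dioxolan-2-yl)ethyl]cyclohex-2-ene-1-carboxylate F1. Condensation with tert-butyl L-valinate (cat. AcOH, molecular sieves, toluene) gives the chiral enamino ester ethyl 6-{[(2S)-1-tert-butoxy-3-methyl-1-oxobutan-2-yl]amino}-3-methyl-2-[2-(2-methyl-1,3-dioxolan-2-yl)ethyl]cyclohexa-1(6),2-diene-1-carboxylate F2. Deprotonation with LiN(i-Pr)2 and C-methylation with MeI, an auxiliary-controlled alkylation of the chelated lithio enamine in which the solvent additive (or tert-butyl D-valinate) is chosen so that the (R) centre results, gives the imino ester ethyl (1R)-6-{[(2S)-1-tert-butoxy-3-methyl-1-oxobutan-2-yl]imino}-1,3-dimethyl-2-[2-(2-methyl-1,3-dioxolan-2-yl)ethyl]cyclohex-2-ene-1-carboxylate F3. Hydrolysis in buffered aqueous acetic acid releases the auxiliary and gives 11.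

Step 9. The process at risk is incomplete second deprotonation of 16, the ylide acting as a base towards the keto aldehyde (enolisation at C6 or deformylation), or loss of Z selectivity, after which the phosphonate cannot reach the C5 ketone. The fallback sets out from 13 and comes back at 20, building the same chain by allylic substitution in place of the Wittig reaction. CH2=CHMgBr (THF, −78 °C) adds to the aldehyde of 13 in preference to the hindered ketone to give the allylic alcohol (2S)-2-(1-hydroxyprop-2-en-1-yl)-2,4-dimethyl-3-[2-(2-methyl-1,3-dioxolan-2-yl)ethyl]cyclohex-3-en-1-one F4. ClCO2Me and pyridine give the methyl carbonate methyl 1-{(1S)-1,3-dimethyl-6-oxo-2-[2-(2-methyl-1,3-dioxolan-2-yl)ethyl]cyclohex-2-en-1-yl}prop-2-en-1-yl carbonate F5. Tsuji–Trost allylation of 14 with Pd(PPh3)4 (THF, 50 °C), the nucleophile entering at the unsubstituted allyl terminus, gives the E keto phosphonate methyl (4E)-2-(diethoxyphosphoryl)-5-{(1R)-1,3-dimethyl-6-oxo-2-[2-(2-methyl-1,3-dioxolan-2-yl)ethyl]cyclohex-2-en-1-yl}pent-4-enoate F6. Hydrogenation of the disubstituted alkene with H2 and RhCl(PPh3)3 gives the saturated keto phosphonate methyl 2-(diethoxyphosphoryl)-5-{(1R)-1,3-dimethyl-6-oxo-2-[2-(2-methyl-1,3-dioxolan-2-yl)ethyl]cyclohex-2-en-1-yl}pentanoate F7. NaH (THF, reflux) then closes ring A by intramolecular Horner–Wadsworth–Emmons olefination to 20.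

Step 11. The process at risk is over-reduction of the ester, protonation of the enolate in ammonia before methyl iodide arrives, or insufficient facial selectivity in the one-flask alkylation. The fallback sets out from 20 and comes back at 22, separating reduction from alkylation. Li/NH3 with t-BuOH followed by an NH4Cl quench gives the trans-fused saturated ester methyl (4aS,8aS)-4a,6-dimethyl-5-[2-(2-methyl-1,3-dioxolan-2-yl)ethyl]-1,2,3,4,4a,7,8,8a-octahydronaphthalene-1-carboxylate F8 (C1 epimers). Its enolate is regenerated with LiN(i-Pr)2 in THF–DMPU at −78 °C and methylated with MeI, the established equatorial alkylation of C4 ester enolates of 10-methyl-trans-decalins, to give 22.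

**Further compounds**
F1 | step 5 | ethyl 3-methyl-6-oxo-2-[2-(2-methyl-1,3-dioxolan-2-yl)ethyl]cyclohex-2-ene-1-carboxylate (racemic) | CCOC(=O)C1C(=O)CCC(C)=C1CCC2(C)OCCO2
F2 | step 5 | ethyl 6-{[(2S)-1-tert-butoxy-3-methyl-1-oxobutan-2-yl]amino}-3-methyl-2-[2-(2-methyl-1,3-dioxolan-2-yl)ethyl]cyclohexa-1(6),2-diene-1-carboxylate | CCOC(=O)C1=C(N[C@@H](C(C)C)C(=O)OC(C)(C)C)CCC(C)=C1CCC2(C)OCCO2
F3 | step 5 | ethyl (1R)-6-{[(2S)-1-tert-butoxy-3-methyl-1-oxobutan-2-yl]imino}-1,3-dimethyl-2-[2-(2-methyl-1,3-dioxolan-2-yl)ethyl]cyclohex-2-ene-1-carboxylate | CCOC(=O)[C@@]1(C)C(=N[C@@H](C(C)C)C(=O)OC(C)(C)C)CCC(C)=C1CCC2(C)OCCO2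
F4 | step 9 | (2S)-2-(1-hydroxyprop-2-en-1-yl)-2,4-dimethyl-3-[2-(2-methyl-1,3-dioxolan-2-yl)ethyl]cyclohex-3-en-1-one (carbinol epimers) | C=CC(O)[C@@]1(C)C(=O)CCC(C)=C1CCC2(C)OCCO2
F5 | step 9 | methyl 1-{(1S)-1,3-dimethyl-6-oxo-2-[2-(2-methyl-1,3-dioxolan-2-yl)ethyl]cyclohex-2-en-1-yl}prop-2-en-1-yl carbonate | C=CC(OC(=O)OC)[C@@]1(C)C(=O)CCC(C)=C1CCC2(C)OCCO2
F6 | step 9 | methyl (4E)-2-(diethoxyphosphoryl)-5-{(1R)-1,3-dimethyl-6-oxo-2-[2-(2-methyl-1,3-dioxolan-2-yl)ethyl]cyclohex-2-en-1-yl}pent-4-enoate | COC(=O)C(C/C=C/[C@@]1(C)C(=O)CCC(C)=C1CCC2(C)OCCO2)P(=O)(OCC)OCC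
F7 | step 9 | methyl 2-(diethoxyphosphoryl)-5-{(1R)-1,3-dimethyl-6-oxo-2-[2-(2-methyl-1,3-dioxolan-2-yl)ethyl]cyclohex-2-en-1-yl}pentanoate | COC(=O)C(CCC[C@@]1(C)C(=O)CCC(C)=C1CCC2(C)OCCO2)P(=O)(OCC)OCC
F8 | step 11 | methyl (4aS,8aS)-4a,6-dimethyl-5-[2-(2-methyl-1,3-dioxolan-2-yl)ethyl]-1,2,3,4,4a,7,8,8a-octahydronaphthalene-1-carboxylate (C1 epimers) | COC(=O)C1CCC[C@]2(C)C(CCC3(C)OCCO3)=C(C)CC[C@@H]12
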